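## Retrosynthetic overview
1. The last bond made is the exocyclic nitrogen–carbon bond between a 2-aminoimidazole (free phenol) and O-silylated 1-methylparabanic acid. That trione ring is made beforehand from N-methylurea and oxalyl chloride.
2. The 2-aminoimidazole ring comes from an alpha-(methylamino) ketone and cyanamide, with the phenol masked as a benzyl ether.
3. The key carbon–carbon bond, C(=O)–CH(Ar), comes from a crossed Claisen condensation of the enolate of tert-butyl (4-methoxyphenyl)acetate with the activated N-Boc-N-methyl amino acid. Acid then removes Boc and t-Bu and triggers decarboxylation.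
4. The amino acid comes from the Boc-sarcosine ethyl ester enolate and 2-(benzyloxy)-3,4-dimethoxybenzyl bromide, which is made from 2,3,4-trimethoxybenzaldehyde.
5. Ring order: imidazolidinetrione ring (side branch), then imidazole ring (main line), then the two rings are joined.

Assumption: the target SMILES holds no stereocentre and no stereogenic double bond, so pyronaamidine is achiral and no enantiocontrol is needed. The sp3 centres in 9, 10, 13 and 15–18 are carried as racemates or mixtures and vanish on aromatisation in step 11.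

## Route

Step 1
Reactants: 1 2,3,4-trimethoxybenzaldehyde
Product: 2 2-hydroxy-3,4-dimethoxybenzaldehyde
Conditions: BCl3 (1.05 equiv), CH2Cl2, 0 °C → rt, 3 h; then H2O
Reagents that add atoms: none
Why: BCl3 chelates between the aldehyde oxygen and the ortho methoxy oxygen, so one equivalent cleaves only the 2-OMe group (chelation-directed Lewis acid ether cleavage) and leaves the 3- and 4-OMe groups intact.

Step 2
Reactants: 2 2-hydroxy-3,4-dimethoxybenzaldehyde
Product: 3 2-(benzyloxy)-3,4-dimethoxybenzaldehyde
Conditions: BnBr (1.2 equiv), K2CO3 (2 equiv), DMF, 60 °C, 6 h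
Reagents that add atoms: benzyl bromide, BrCc1ccccc1
Why: Williamson ether synthesis on the acidic, hydrogen-bonded ortho-hydroxy aldehyde gives a phenol mask that survives strong base, LiOH and short TFA exposure and is removed later by hydrogenolysis.

Step 3
Reactants: 3 2-(benzyloxy)-3,4-dimethoxybenzaldehyde
Product: 4 [2-(benzyloxy)-3,4-dimethoxyphenyl]methanol
Conditions: NaBH4, MeOH/THF, 0 °C, 1 h
Reagents that add atoms: none
Why: Borohydride reduction of an aromatic aldehyde is chemoselective and essentially quantitative, and the ethers are inert.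

Step 4
Reactants: 4 [2-(benzyloxy)-3,4-dimethoxyphenyl]methanol
Product: 5 2-(benzyloxy)-1-(bromomethyl)-3,4-dimethoxybenzene
Conditions: PBr3 (0.4 equiv), Et2O, 0 °C, 1 h; cold aq. NaHCO3 wash; used at once
Reagents that add atoms: phosphorus tribromide, BrP(Br)Br
Why: Activation of the benzylic alcohol as a phosphite and displacement by bromide is fast at 0 °C for this electron-rich benzylic position, and the short cold contact leaves the aryl ethers untouched.

Step 5
Reactants: 6 sarcosine ethyl ester hydrochloride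
Product: 7 ethyl N-(tert-butoxycarbonyl)-N-methylglycinate (Boc-Sar-OEt)
Conditions: Boc2O (1.1 equiv), NaHCO3 (2.5 equiv), THF/H2O, rt, 12 h
Reagents that add atoms: di-tert-butyl dicarbonate, CC(C)(C)OC(=O)OC(=O)OC(C)(C)C
Why: Carbamate protection of the liberated secondary amine under Schotten–Baumann-type conditions gives a glycine equivalent with no N–H that already carries the N-methyl group of the target.

Step 6
Reactants: 5 2-(benzyloxy)-1-(bromomethyl)-3,4-dimethoxybenzene; 7 ethyl N-(tert-butoxycarbonyl)-N-methylglycinate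
Product: 9 ethyl 3-[2-(benzyloxy)-3,4-dimethoxyphenyl]-2-[(tert-butoxycarbonyl)(methyl)amino]propanoate (racemic), via lithium enolate 8 (not isolated)
Conditions: 7 (1.3 equiv), LiN(iPr)2 (1.3 equiv), THF, −78 °C, 45 min; then 5, −78 → −20 °C, 3 h; aq. NH4Cl
Reagents that add atoms: lithium diisopropylamide LiN(iPr)2, [Li+].CC(C)[N-]C(C)C (lithium of 8 only; nothing from it stays in 9)
Why: SN2 alkylation of a fully formed ester enolate with a highly reactive benzylic bromide stops at monoalkylation for steric reasons, and the new stereocentre is formed racemic on purpose because it becomes sp2 in step 11.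

Step 7
Reactants: 9 ethyl 3-[2-(benzyloxy)-3,4-dimethoxyphenyl]-2-[(tert-butoxycarbonyl)(methyl)amino]propanoate
Product: 10 3-[2-(benzyloxy)-3,4-dimethoxyphenyl]-2-[(tert-butoxycarbonyl)(methyl)amino]propanoic acid (racemic)
Conditions: LiOH·H2O (3 equiv), THF/MeOH/H2O, rt, 12 h; then 1 N HCl to pH 3
Reagents that add atoms: lithium hydroxide, [Li+].[OH-]
Why: Saponification of the ethyl ester leaves the Boc carbamate and all ethers intact, and epimerisation is irrelevant for a racemate.

Step 8
Reactants: 11 (4-methoxyphenyl)acetic acid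
Product: 12 tert-butyl (4-methoxyphenyl)acetate
Conditions: Boc2O (1.5 equiv), DMAP (0.2 equiv), t-BuOH, 35 °C, 16 h
Reagents that add atoms: tert-butanol, CC(C)(C)O
Why: DMAP-catalysed esterification through the mixed carbonic anhydride gives, under neutral conditions, a tert-butyl ester that resists self-condensation and is later removed by acid together with the Boc group.

Step 9
Reactants: 10 3-[2-(benzyloxy)-3,4-dimethoxyphenyl]-2-[(tert-butoxycarbonyl)(methyl)amino]propanoic acid; 12 tert-butyl (4-methoxyphenyl)acetate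
Product: 15 tert-butyl 5-[2-(benzyloxy)-3,4-dimethoxyphenyl]-4-[(tert-butoxycarbonyl)(methyl)amino]-2-(4-methoxyphenyl)-3-oxopentanoate (diastereomer/enol mixture), via acyl imidazolide 13 (not isolated), via lithium enolate 14 (not isolated)
Conditions: 10, Im2CO (1.1 equiv), THF, rt, 1 h (flask A); 12 (3.3 equiv), LiN(SiMe3)2 (3.2 equiv), THF, −78 °C, 45 min (flask B); A into B, −78 → 0 °C, 3 h; cold 1 N HCl
Reagents that add atoms: 1,1'-carbonyldiimidazole, O=C(n1ccnc1)n1ccnc1 (imidazolyl group of 13 only); lithium bis(trimethylsilyl)amide LiN(SiMe3)2, [Li+].C[Si](C)(C)[N-][Si](C)(C)C (lithium of 14 only)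
Why: In this crossed Claisen condensation the tert-butyl arylacetate enolate, which does not self-condense, is acylated at carbon by the acyl imidazolide and surplus enolate irreversibly deprotonates the acidic alpha-aryl beta-keto ester (and the freed imidazole), while the new alpha-aryl stereocentre is uncontrolled and irrelevant because it is lost in step 10.

Step 10
Reactants: 15 tert-butyl 5-[2-(benzyloxy)-3,4-dimethoxyphenyl]-4-[(tert-butoxycarbonyl)(methyl)amino]-2-(4-methoxyphenyl)-3-oxopentanoate
Product: 17 4-[2-(benzyloxy)-3,4-dimethoxyphenyl]-1-(4-methoxyphenyl)-3-(methylamino)butan-2-one trifluoroacetate (racemic), via beta-keto acid salt 16 (not isolated)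
Conditions: TFA/CH2Cl2 1:1, 0 °C → rt, 3 h; evaporate; MeCN, 50 °C, 1 h
Reagents that add atoms: trifluoroacetic acid, OC(=O)C(F)(F)F (counter-ion of the salt)
Why: Acidolysis removes the Boc group and the tert-butyl ester together, the alpha-aryl beta-keto acid then decarboxylates through the usual cyclic transition state, and the amine stays protonated throughout so that neither lactamisation to a tetramic acid nor amino ketone self-condensation can occur, while the aryl benzyl and methyl ethers survive the short TFA exposure.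

Step 11
Reactants: 17 4-[2-(benzyloxy)-3,4-dimethoxyphenyl]-1-(4-methoxyphenyl)-3-(methylamino)butan-2-one trifluoroacetate
Product: 19 5-[2-(benzyloxy)-3,4-dimethoxybenzyl]-4-(4-methoxybenzyl)-1-methyl-1H-imidazol-2-amine, via guanidine 18 (not isolated)
Conditions: NH2CN (50% aq., 10 equiv), EtOH/H2O 1:1, pH 4.5, 95 °C, 3 h; then aq. Na2CO3
Reagents that add atoms: cyanamide, NC#N
Why: In this Marckwald-type 2-aminoimidazole synthesis the secondary amine adds to cyanamide, the resulting guanidine cyclises onto the ketone, and dehydration with tautomerisation aromatises the ring, which erases the last sp3 stereocentre and places N-methyl next to the carbon bearing the trioxygenated benzyl group.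

Step 12
Reactants: 19 5-[2-(benzyloxy)-3,4-dimethoxybenzyl]-4-(4-methoxybenzyl)-1-methyl-1H-imidazol-2-amine
Product: 20 6-{[2-amino-4-(4-methoxybenzyl)-1-methyl-1H-imidazol-5-yl]methyl}-2,3-dimethoxyphenol
Conditions: H2 (1 atm), 10% Pd/C, MeOH, rt, 6 h
Reagents that add atoms: none
Why: Catalytic hydrogenolysis cleaves only the benzylic carbon–oxygen bond of the aryl benzyl ether, and it is run before the reducible acylamidine unit is installed.

Step 13
Reactants: 21 N-methylurea
Product: 22 1-methylimidazolidine-2,4,5-trione (1-methylparabanic acid)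
Conditions: (COCl)2 (1.1 equiv), THF, 0 °C → reflux, 2 h
Reagents that add atoms: oxalyl chloride, O=C(Cl)C(=O)Cl
Why: Double N-acylation of the urea by the bis-electrophile closes the five-membered trione ring, driven by loss of HCl.

Step 14
Reactants: 22 1-methylimidazolidine-2,4,5-trione
Product: 23 1-methyl-4-[(trimethylsilyl)oxy]-1H-imidazole-2,5-dione
Conditions: N,O-bis(trimethylsilyl)acetamide (1.2 equiv), MeCN, reflux, 1 h; solvent stripped, moisture-sensitive residue used at once
Reagents that add atoms: N,O-bis(trimethylsilyl)acetamide, CC(=N[Si](C)(C)C)O[Si](C)(C)C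
Why: Silylation of the only imide N–H/C=O pair turns the carbonyl next to the unsubstituted nitrogen into a silyl imidate, an activated electrophile with a good leaving group.

Step 15
Reactants: 20 6-{[2-amino-4-(4-methoxybenzyl)-1-methyl-1H-imidazol-5-yl]methyl}-2,3-dimethoxyphenol; 23 1-methyl-4-[(trimethylsilyl)oxy]-1H-imidazole-2,5-dione
Product: 24 pyronaamidine
Conditions: 23 (2.5 equiv), toluene, reflux, 16 h; then MeOH, rt
Reagents that add atoms: none
Why: Addition–elimination of the exocyclic 2-amino group at the silyl imidate carbon with loss of Me3SiOH gives the conjugated acylamidine, and any aryl silyl ether formed by silyl transfer to the phenol is cleaved in the methanol work-up.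

## Compound list
1 | 2,3,4-trimethoxybenzaldehyde | COc1ccc(C=O)c(OC)c1OC | starting material
2 | 2-hydroxy-3,4-dimethoxybenzaldehyde | COc1ccc(C=O)c(O)c1OC | intermediate
3 | 2-(benzyloxy)-3,4-dimethoxybenzaldehyde | COc1ccc(C=O)c(OCc2ccccc2)c1OC | intermediate
4 | [2-(benzyloxy)-3,4-dimethoxyphenyl]methanol | COc1ccc(CO)c(OCc2ccccc2)c1OC | intermediate
5 | 2-(benzyloxy)-1-(bromomethyl)-3,4-dimethoxybenzene | COc1ccc(CBr)c(OCc2ccccc2)c1OC | intermediate
6 | sarcosine ethyl ester hydrochloride | CCOC(=O)CNC.Cl | starting material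
7 | ethyl N-(tert-butoxycarbonyl)-N-methylglycinate | CCOC(=O)CN(C)C(=O)OC(C)(C)C | intermediate
8 | lithium enolate of 7 (not isolated) | [Li+].CCOC([O-])=CN(C)C(=O)OC(C)(C)C | intermediate
9 | ethyl 3-[2-(benzyloxy)-3,4-dimethoxyphenyl]-2-[(tert-butoxycarbonyl)(methyl)amino]propanoate (racemic) | CCOC(=O)C(Cc1ccc(OC)c(OC)c1OCc1ccccc1)N(C)C(=O)OC(C)(C)C | intermediate
10 | 3-[2-(benzyloxy)-3,4-dimethoxyphenyl]-2-[(tert-butoxycarbonyl)(methyl)amino]propanoic acid (racemic) | OC(=O)C(Cc1ccc(OC)c(OC)c1OCc1ccccc1)N(C)C(=O)OC(C)(C)C | intermediate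
11 | (4-methoxyphenyl)acetic acid | COc1ccc(CC(=O)O)cc1 | starting material
12 | tert-butyl (4-methoxyphenyl)acetate | COc1ccc(CC(=O)OC(C)(C)C)cc1 | intermediate
13 | acyl imidazolide of 10, tert-butyl N-{3-[2-(benzyloxy)-3,4-dimethoxyphenyl]-1-(1H-imidazol-1-yl)-1-oxopropan-2-yl}-N-methylcarbamate (not isolated) | O=C(n1ccnc1)C(Cc1ccc(OC)c(OC)c1OCc1ccccc1)N(C)C(=O)OC(C)(C)C | intermediate
14 | lithium enolate of 12 (not isolated) | [Li+].COc1ccc(C=C([O-])OC(C)(C)C)cc1 | intermediate
15 | tert-butyl 5-[2-(benzyloxy)-3,4-dimethoxyphenyl]-4-[(tert-butoxycarbonyl)(methyl)amino]-2-(4-methoxyphenyl)-3-oxopentanoate (diastereomer/enol mixture) | CC(C)(C)OC(=O)C(c1ccc(OC)cc1)C(=O)C(Cc1ccc(OC)c(OC)c1OCc1ccccc1)N(C)C(=O)OC(C)(C)C | intermediate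
16 | 5-[2-(benzyloxy)-3,4-dimethoxyphenyl]-2-(4-methoxyphenyl)-4-(methylamino)-3-oxopentanoic acid trifluoroacetate (not isolated) | CNC(Cc1ccc(OC)c(OC)c1OCc1ccccc1)C(=O)C(C(=O)O)c1ccc(OC)cc1.OC(=O)C(F)(F)F | intermediate
17 | 4-[2-(benzyloxy)-3,4-dimethoxyphenyl]-1-(4-methoxyphenyl)-3-(methylamino)butan-2-one trifluoroacetate (racemic) | CNC(Cc1ccc(OC)c(OC)c1OCc1ccccc1)C(=O)Cc1ccc(OC)cc1.OC(=O)C(F)(F)F | intermediate
18 | 1-{1-[2-(benzyloxy)-3,4-dimethoxyphenyl]-4-(4-methoxyphenyl)-3-oxobutan-2-yl}-1-methylguanidine (not isolated) | CN(C(N)=N)C(Cc1ccc(OC)c(OC)c1OCc1ccccc1)C(=O)Cc1ccc(OC)cc1 | intermediate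
19 | 5-[2-(benzyloxy)-3,4-dimethoxybenzyl]-4-(4-methoxybenzyl)-1-methyl-1H-imidazol-2-amine | COc1ccc(Cc2nc(N)n(C)c2Cc2ccc(OC)c(OC)c2OCc2ccccc2)cc1 | intermediate
20 | 6-{[2-amino-4-(4-methoxybenzyl)-1-methyl-1H-imidazol-5-yl]methyl}-2,3-dimethoxyphenol | COc1ccc(Cc2nc(N)n(C)c2Cc2ccc(OC)c(OC)c2O)cc1 | intermediate
21 | N-methylurea | CNC(N)=O | starting material
22 | 1-methylimidazolidine-2,4,5-trione (1-methylparabanic acid) | CN1C(=O)NC(=O)C1=O | intermediate
23 | 1-methyl-4-[(trimethylsilyl)oxy]-1H-imidazole-2,5-dione | CN1C(=O)N=C(O[Si](C)(C)C)C1=O | intermediate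
24 | pyronaamidine | COc1ccc(Cc2nc(NC3=NC(=O)N(C)C3=O)n(C)c2Cc2ccc(OC)c(OC)c2O)cc1 | target

## Step count and risks
Total step count: 15.
Longest linear sequence: 11 steps (steps 1, 2, 3, 4, 6, 7, 9, 10, 11, 12, 15).

**Risk 1, step 6.** Bromide 5 is very electron-rich and can decompose or oligomerise, and the hard enolate 8 can self-condense. The fallback sets out from 5 and comes back at 9.
- Bromide 5 alkylates commercial ethyl N-(diphenylmethylene)glycinate under solid–liquid phase-transfer conditions (K2CO3, Bu4NBr, MeCN, reflux). This soft, stabilised aza-allyl anion is formed only in low concentration.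
- The product is ethyl 3-[2-(benzyloxy)-3,4-dimethoxyphenyl]-2-[(diphenylmethylidene)amino]propanoate F1.
- 1 N HCl in THF at rt, followed by basification, hydrolyses the imine to ethyl 2-amino-3-[2-(benzyloxy)-3,4-dimethoxyphenyl]propanoate F2.
- Boc2O and NaHCO3 in THF/H2O give ethyl 3-[2-(benzyloxy)-3,4-dimethoxyphenyl]-2-[(tert-butoxycarbonyl)amino]propanoate F3.
- NaH and MeI in DMF at 0 °C N-methylate the carbamate to give 9.

**Risk 2, step 9.** A stabilised enolate must acylate a hindered N-methyl carbamate acyl donor, so conversion may be slow or oxygen acylation may compete. The fallback sets out from 10 and comes back at 17.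
- Acid 10 is activated with 1,1'-carbonyldiimidazole as before (13) and treated with N,O-dimethylhydroxylamine hydrochloride. This gives the Weinreb amide tert-butyl N-{3-[2-(benzyloxy)-3,4-dimethoxyphenyl]-1-[methoxy(methyl)amino]-1-oxopropan-2-yl}-N-methylcarbamate F4.
- Commercial 4-methoxybenzylmagnesium chloride in THF at 0 °C adds once through the stable chelate. This gives tert-butyl N-{1-[2-(benzyloxy)-3,4-dimethoxyphenyl]-4-(4-methoxyphenyl)-3-oxobutan-2-yl}-N-methylcarbamate F5.
- TFA/CH2Cl2 at rt removes the Boc group to give 17.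

**Risk 3, step 15.** Compound 20 offers three silylatable or nucleophilic sites, so conversion may be low or phenol-derived by-products may form on the most valuable material. The fallback sets out from 19 and comes back at 24, bypassing 20.
- The benzyl ether 19 is condensed with 23 in refluxing toluene to give O-benzylpyronaamidine F6.
- The benzyl group is then removed without reduction, using BCl3 (5 equiv) and pentamethylbenzene (5 equiv) in CH2Cl2 at −78 °C with a cold MeOH quench. These conditions spare the acylamidine double bond and the methyl ethers and give 24.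

## Further compounds
F1 | step 6 | ethyl 3-[2-(benzyloxy)-3,4-dimethoxyphenyl]-2-[(diphenylmethylidene)amino]propanoate | CCOC(=O)C(Cc1ccc(OC)c(OC)c1OCc1ccccc1)N=C(c1ccccc1)c1ccccc1
F2 | step 6 | ethyl 2-amino-3-[2-(benzyloxy)-3,4-dimethoxyphenyl]propanoate | CCOC(=O)C(N)Cc1ccc(OC)c(OC)c1OCc1ccccc1
F3 | step 6 | ethyl 3-[2-(benzyloxy)-3,4-dimethoxyphenyl]-2-[(tert-butoxycarbonyl)amino]propanoate | CCOC(=O)C(Cc1ccc(OC)c(OC)c1OCc1ccccc1)NC(=O)OC(C)(C)C
F4 | step 9 | tert-butyl N-{3-[2-(benzyloxy)-3,4-dimethoxyphenyl]-1-[methoxy(methyl)amino]-1-oxopropan-2-yl}-N-methylcarbamate | CON(C)C(=O)C(Cc1ccc(OC)c(OC)c1OCc1ccccc1)N(C)C(=O)OC(C)(C)C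
F5 | step 9 | tert-butyl N-{1-[2-(benzyloxy)-3,4-dimethoxyphenyl]-4-(4-methoxyphenyl)-3-oxobutan-2-yl}-N-methylcarbamate | COc1ccc(CC(=O)C(Cc2ccc(OC)c(OC)c2OCc2ccccc2)N(C)C(=O)OC(C)(C)C)cc1
F6 | step 15 | O-benzylpyronaamidine | COc1ccc(Cc2nc(NC3=NC(=O)N(C)C3=O)n(C)c2Cc2ccc(OC)c(OC)c2OCc2ccccc2)cc1
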